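**Plan**

- Retrosynthesis (eremophilane numbering; ring A = C1–C5 and C10, ring B = C5–C10, C14 on C5, C15 on C4): cut the ester C–O bond at C3, then C7=C11 (acetone aldol), C3–O/C4–H (hydration of a C3=C4 olefin) and C9–O (enolate oxidation), then ring A at C1–C2 and C3–C4, then ring B at C9–C10 and C5–C6.
- Enabling feature: C1 is the vinylogous (γ) carbon of the C8 carbonyl through C9=C10, and C4 is a methyl-bearing carbon on the quaternary C5, that is, a latent acetyl carbonyl. A two-carbon vinylphosphonium unit (C2–C3) can therefore be stitched between a dienolate carbon and a ketone in one Michael–Wittig operation on a monocyclic ring B enone.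
- Forward order: ring B (Michael addition, proline aldol condensation), ring A by the annulation, trans ring fusion and C9–OH (dissolving-metal reduction, enolate hydroxylation), isopropylidene (acetone aldol condensation), C3–OH/C4–H (hydroboration), acylation with the separately made trienoic acid, desilylation.
- Stereochemistry: C5 comes from the enantiotopic-group-selective proline aldol; C10, C9, C3 and C4 are relayed from the axial C5 methyl (trans protonation, α-face oxidation, α-face syn hydroboration). The triene geometry comes from (E)-oct-2-enal, syn carboalumination and an (E)-selective Heck reaction.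

Key step: step 3

Assumption: one enantiomer of proline is taken to select the acetyl group that gives (S)-configured C5 in step 2; which one does so is to be established on the first run.

**Route**

Step 1
Reactants: 1 3-methylpentane-2,4-dione; 2 but-3-en-2-one (methyl vinyl ketone)
Product: 3 3-acetyl-3-methylheptane-2,6-dione
Conditions: Et3N (10 mol%), CH2Cl2, 25 °C
Reagents that add atoms: none
Why: Amine-catalysed Michael addition of the acidic methine of the 1,3-diketone to the vinyl ketone should give the triketone, in which C5 is still prochiral (two identical acetyl groups), so no stereocentre is formed.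

Step 2
Reactants: 3 3-acetyl-3-methylheptane-2,6-dione
Product: 4 (S)-4-acetyl-3,4-dimethylcyclohex-2-en-1-one
Conditions: proline (30 mol%; enantiomer chosen for the (S) configuration at C5), 1 M aq HClO4 (15 mol%), MeCN, 80 °C
Reagents that add atoms: none
Why: In this Hajos–Parrish-type proline-catalysed aldol condensation the enamine of the unhindered side-chain methyl ketone should attack one of the two enantiotopic acetyl carbonyls through the carboxylic-acid-organised transition state, which sets the quaternary centre C5 as (S), and acid-promoted dehydration then gives the C9=C10 enone of ring B.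

Step 3
Reactants: 4 (S)-4-acetyl-3,4-dimethylcyclohex-2-en-1-one; 5 vinyltriphenylphosphonium bromide
Product: 8 (R)-4a,5-dimethyl-4,4a,7,8-tetrahydronaphthalen-2(3H)-one, via potassium dienolate 6 (not isolated), via phosphorus ylide 7 (not isolated)
Conditions: KN(SiMe3)2 (0.95 equiv), THF, −78 → 0 °C; then 5 (1.2 equiv), THF/DMF, 0 → 60 °C
Reagents that add atoms: none
Why: Proposed new method: the thermodynamic extended enolate 6 (deprotonated at the C1 methyl, the only γ-position because C5 is quaternary) should add through C1 to the β-carbon of the vinylphosphonium salt to form the C1–C2 bond and the non-stabilised ylide 7, whose carbanionic C3 then attacks the C4 acetyl carbonyl and forms the C3=C4 bond with loss of Ph3PO; the closest known reaction type is the Schweizer annulation, in which a stabilised carbanion carrying a ketone adds to vinyltriphenylphosphonium bromide and closes a cycloalkene by intramolecular Wittig reaction, here extended to a vinylogous ketone enolate. Ring A closes in the 6-exo-trig mode (ylide carbon onto the acetyl C=O), followed by cycloreversion of the oxaphosphetane. No stereocentre is created, the C5 centre is not touched, and the endocyclic position of the new trisubstituted olefin leaves no geometry to control. The step needs C-attack at C1 and not at C9 or C7: the conjugate addition to the phosphonium salt is reversible (the ylide can expel the enolate), only the C1 adduct reaches the acetyl group through an unstrained fused transition state, the C9 and C7 adducts would have to close bridged bicyclo[3.3.1]nonenes, and closure onto C8 would give a bridgehead olefin. Equilibration to the extended enolate before the salt is added (slight deficit of base, 0 °C) should keep the kinetic C7 and acetyl enolates low.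

Step 4
Reactants: 8 (R)-4a,5-dimethyl-4,4a,7,8-tetrahydronaphthalen-2(3H)-one
Product: 10 (1S,4aS,8aR)-1-hydroxy-4a,5-dimethyl-3,4,4a,7,8,8a-hexahydronaphthalen-2(1H)-one, via lithium enolate 9 (not isolated)
Conditions: Li (2.3 equiv), t-BuOH (1.0 equiv), NH3(l)/THF, −78 °C; isoprene; NH3 removed, THF, −78 °C; Davis oxaziridine (1.3 equiv); aq NH4Cl
Reagents that add atoms: 2-(phenylsulfonyl)-3-phenyloxaziridine (Davis oxaziridine), O=S(=O)(N1OC1c1ccccc1)c1ccccc1
Why: Dissolving-metal reduction of the enone should give the C8 lithium enolate of the trans-fused ketone regiospecifically (protonation of the C10 carbanion on the face opposite the C5 methyl sets C10–H α), and the Davis oxaziridine should then hydroxylate this enolate at C9 from the α face, away from the axial C5 methyl, to give the equatorial 9α-alcohol, the isolated C3=C4 olefin being inert to both reagents.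

Step 5
Reactants: 10 (1S,4aS,8aR)-1-hydroxy-4a,5-dimethyl-3,4,4a,7,8,8a-hexahydronaphthalen-2(1H)-one
Product: 11 (1S,4aS,8aR)-1-[(tert-butyldimethylsilyl)oxy]-4a,5-dimethyl-3,4,4a,7,8,8a-hexahydronaphthalen-2(1H)-one
Conditions: TBSOTf, 2,6-lutidine, CH2Cl2, −78 → 0 °C
Reagents that add atoms: tert-butyldimethylsilyl trifluoromethanesulfonate, CC(C)(C)[Si](C)(C)OS(=O)(=O)C(F)(F)F
Why: Silylation of the secondary α-ketol with the silyl triflate and a hindered pyridine base should mask O9 for the enolate chemistry that follows without touching any stereocentre.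

Step 6
Reactants: 11 (1S,4aS,8aR)-1-[(tert-butyldimethylsilyl)oxy]-4a,5-dimethyl-3,4,4a,7,8,8a-hexahydronaphthalen-2(1H)-one; 12 propan-2-one (acetone)
Product: 14 (1S,4aS,8aR)-1-[(tert-butyldimethylsilyl)oxy]-3-(2-hydroxypropan-2-yl)-4a,5-dimethyl-3,4,4a,7,8,8a-hexahydronaphthalen-2(1H)-one (either C3 epimer), via lithium enolate 13 (not isolated)
Conditions: LiN(iPr)2 (1.1 equiv), THF, −78 °C; then acetone (3 equiv), −78 °C; AcOH quench
Reagents that add atoms: none
Why: Kinetic deprotonation by the lithium amide should occur at C7, the only methylene flanking the carbonyl (C9 carries the silyloxy group), and aldol addition of this enolate to acetone should give the tertiary β-hydroxy ketone, whose C7 configuration is of no consequence because it is removed in step 7.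

Step 7
Reactants: 14 (1S,4aS,8aR)-1-[(tert-butyldimethylsilyl)oxy]-3-(2-hydroxypropan-2-yl)-4a,5-dimethyl-3,4,4a,7,8,8a-hexahydronaphthalen-2(1H)-one
Product: 16 (1S,4aS,8aR)-1-[(tert-butyldimethylsilyl)oxy]-4a,5-dimethyl-3-(propan-2-ylidene)-3,4,4a,7,8,8a-hexahydronaphthalen-2(1H)-one, via tertiary mesylate 15 (not isolated)
Conditions: MsCl, Et3N, CH2Cl2, 0 °C; then DBU, 25 → 40 °C
Reagents that add atoms: none
Why: Mesylation of the tertiary alcohol through sulfene and E1cB elimination through the C7 enolate should give the conjugated tetrasubstituted C7=C11 enone (the isopropylidene group), the base also moving any β,γ-isomer into conjugation.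

Step 8
Reactants: 16 (1S,4aS,8aR)-1-[(tert-butyldimethylsilyl)oxy]-4a,5-dimethyl-3-(propan-2-ylidene)-3,4,4a,7,8,8a-hexahydronaphthalen-2(1H)-one
Product: 18 (1S,4aR,5R,6R,8aR)-1-[(tert-butyldimethylsilyl)oxy]-4a,5-dimethyl-3-(propan-2-ylidene)decahydronaphthalene-2,6-diol (either C2 epimer), via organoborane 17 (not isolated)
Conditions: BH3·THF (3 equiv), THF, 0 → 25 °C; then 30% H2O2, aq NaOAc, 0 → 25 °C
Reagents that add atoms: hydrogen peroxide, OO
Why: Hydroboration–oxidation of the trisubstituted C3=C4 olefin should occur anti-Markovnikov and syn from the α face, opposite the axial C5 methyl, which places OH on C3 (α, equatorial) and H on C4 (so that C15 is β), while the C8 carbonyl is reduced at the same time to an allylic alcohol that step 9 reoxidises.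

Step 9
Reactants: 18 (1S,4aR,5R,6R,8aR)-1-[(tert-butyldimethylsilyl)oxy]-4a,5-dimethyl-3-(propan-2-ylidene)decahydronaphthalene-2,6-diol
Product: 19 (1S,4aR,5R,6R,8aR)-1-[(tert-butyldimethylsilyl)oxy]-6-hydroxy-4a,5-dimethyl-3-(propan-2-ylidene)octahydronaphthalen-2(1H)-one
Conditions: MnO2 (excess), CH2Cl2, 25 °C
Reagents that add atoms: none
Why: MnO2 should oxidise only the allylic C8 alcohol back to the enone and leave the saturated secondary C3 alcohol untouched (chemoselective allylic oxidation), so that both C8 epimers converge.

Step 10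
Reactants: 20 (E)-oct-2-enal
Product: 21 (E)-non-3-en-1-yne
Conditions: Me3SiCHN2, n-BuLi, THF, −78 °C; then 20, −78 → 25 °C
Reagents that add atoms: (trimethylsilyl)diazomethane, C[Si](C)(C)C=[N+]=[N-]
Why: In this Colvin homologation the lithiated silyldiazomethane adds to the aldehyde, Peterson-type loss of silanolate and of N2 gives an alkylidene carbene, and its 1,2-hydrogen shift should give the terminal enyne with the (E)-olefin unchanged.

Step 11
Reactants: 21 (E)-non-3-en-1-yne
Product: 23 (1E,3E)-1-iodo-2-methylnona-1,3-diene, via alkenylalane 22 (not isolated)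
Conditions: Me3Al (2 equiv), Cp2ZrCl2 (25 mol%), CH2Cl2, 0 → 25 °C; then I2, THF, −30 → 0 °C
Reagents that add atoms: trimethylaluminium, C[Al](C)C; iodine, II
Why: Zirconium-catalysed methylalumination of the terminal alkyne (Negishi carboalumination) is a syn addition that places methyl on the internal carbon, and iodinolysis of the alkenyl–aluminium bond with retention should give the (1E,3E)-dienyl iodide, which fixes the geometry of the trisubstituted olefin of the acid.

Step 12
Reactants: 23 (1E,3E)-1-iodo-2-methylnona-1,3-diene; 24 ethyl acrylate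
Product: 25 ethyl (2E,4E,6E)-5-methyldodeca-2,4,6-trienoate
Conditions: Pd(OAc)2 (5 mol%), K2CO3, Bu4NCl, DMF, 25–50 °C
Reagents that add atoms: none
Why: In this Heck reaction under ligand-free phase-transfer conditions, oxidative addition of the alkenyl iodide to zerovalent palladium with retention, syn insertion of the acrylate and syn β-hydride elimination should give the (2E) olefin and hence the all-(E) trienoate.

Step 13
Reactants: 25 ethyl (2E,4E,6E)-5-methyldodeca-2,4,6-trienoate
Product: 26 (2E,4E,6E)-5-methyldodeca-2,4,6-trienoic acid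
Conditions: LiOH, THF/H2O, 25 °C; then 1 M HCl
Reagents that add atoms: lithium hydroxide, [Li+].[OH-]
Why: Saponification of the ethyl ester with hydroxide followed by acidification should release the trienoic acid without affecting the olefin geometry.

Step 14
Reactants: 19 (1S,4aR,5R,6R,8aR)-1-[(tert-butyldimethylsilyl)oxy]-6-hydroxy-4a,5-dimethyl-3-(propan-2-ylidene)octahydronaphthalen-2(1H)-one; 26 (2E,4E,6E)-5-methyldodeca-2,4,6-trienoic acid
Product: 27 9-O-(tert-butyldimethylsilyl) ether of the target (3-O-trienoyl ester of 19)
Conditions: DCC, DMAP (cat.), CH2Cl2, 0 → 25 °C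
Reagents that add atoms: none
Why: Steglich esterification (carbodiimide activation, acyl transfer through the acylpyridinium ion) should acylate the only free hydroxyl, the equatorial C3 alcohol, with retention at C3, O9 being masked as the silyl ether.

Step 15
Reactants: 27 9-O-(tert-butyldimethylsilyl) ether of the target
Product: 28 (3R,4R,5R,9S,10R)-9-hydroxy-8-oxoeremophil-7(11)-en-3-yl (2E,4E,6E)-5-methyldodeca-2,4,6-trienoate (CNP0211657.1)
Conditions: HF·pyridine, THF/pyridine, 0 → 25 °C
Reagents that add atoms: none
Why: Fluoride-mediated cleavage of the silyl ether under buffered conditions should release the 9α-hydroxyl without touching the ester, the triene or the enone, and so give the target.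

**Compound list**

1 | 3-methylpentane-2,4-dione | CC(=O)C(C)C(C)=O | starting material
2 | but-3-en-2-one (methyl vinyl ketone) | CC(=O)C=C | starting material
3 | 3-acetyl-3-methylheptane-2,6-dione | CC(=O)CCC(C)(C(C)=O)C(C)=O | intermediate
4 | (S)-4-acetyl-3,4-dimethylcyclohex-2-en-1-one | CC(=O)[C@@]1(C)CCC(=O)C=C1C | intermediate
5 | vinyltriphenylphosphonium bromide | C=C[P+](c1ccccc1)(c1ccccc1)c1ccccc1.[Br-] | starting material
6 | potassium (S)-4-acetyl-4-methyl-3-methylidenecyclohex-1-en-1-olate (extended enolate of 4) | C=C1C=C([O-])CC[C@]1(C)C(C)=O.[K+] | intermediate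
7 | (S)-4-acetyl-4-methyl-3-[3-(triphenylphosphoranylidene)propyl]cyclohex-2-en-1-one (ylide) | CC(=O)[C@@]1(C)CCC(=O)C=C1CCC=P(c2ccccc2)(c2ccccc2)c2ccccc2 | intermediate
8 | (R)-4a,5-dimethyl-4,4a,7,8-tetrahydronaphthalen-2(3H)-one | CC1=CCCC2=CC(=O)CC[C@]12C | intermediate
9 | lithium (4aS,8aS)-4a,5-dimethyl-3,4,4a,7,8,8a-hexahydronaphthalen-2-olate (trans-fused C8 enolate) | CC1=CCC[C@H]2C=C(O[Li])CC[C@]12C | intermediate
10 | (1S,4aS,8aR)-1-hydroxy-4a,5-dimethyl-3,4,4a,7,8,8a-hexahydronaphthalen-2(1H)-one | CC1=CCC[C@H]2[C@H](O)C(=O)CC[C@]12C | intermediate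
11 | (1S,4aS,8aR)-1-[(tert-butyldimethylsilyl)oxy]-4a,5-dimethyl-3,4,4a,7,8,8a-hexahydronaphthalen-2(1H)-one | CC1=CCC[C@H]2[C@H](O[Si](C)(C)C(C)(C)C)C(=O)CC[C@]12C | intermediate
12 | propan-2-one (acetone) | CC(C)=O | starting material
13 | lithium (1S,4aS,8aR)-1-[(tert-butyldimethylsilyl)oxy]-4a,5-dimethyl-1,4,4a,7,8,8a-hexahydronaphthalen-2-olate (C7 enolate of 11) | CC1=CCC[C@H]2[C@H](O[Si](C)(C)C(C)(C)C)C(O[Li])=CC[C@]12C | intermediate
14 | (1S,4aS,8aR)-1-[(tert-butyldimethylsilyl)oxy]-3-(2-hydroxypropan-2-yl)-4a,5-dimethyl-3,4,4a,7,8,8a-hexahydronaphthalen-2(1H)-one (C3 epimers) | CC1=CCC[C@H]2[C@H](O[Si](C)(C)C(C)(C)C)C(=O)C(C(C)(C)O)C[C@]12C | intermediate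
15 | methanesulfonate of the tertiary alcohol of 14 | CC1=CCC[C@H]2[C@H](O[Si](C)(C)C(C)(C)C)C(=O)C(C(C)(C)OS(C)(=O)=O)C[C@]12C | intermediate
16 | (1S,4aS,8aR)-1-[(tert-butyldimethylsilyl)oxy]-4a,5-dimethyl-3-(propan-2-ylidene)-3,4,4a,7,8,8a-hexahydronaphthalen-2(1H)-one | CC1=CCC[C@H]2[C@H](O[Si](C)(C)C(C)(C)C)C(=O)C(=C(C)C)C[C@]12C | intermediate
17 | organoborane from 16 (idealised: BH2 on C3 from the α face, C8 carbonyl reduced to the O-boryl alcohol) | [BH2][C@@H]1CC[C@H]2[C@H](O[Si](C)(C)C(C)(C)C)C(O[BH2])C(=C(C)C)C[C@]2(C)[C@H]1C | intermediate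
18 | (1S,4aR,5R,6R,8aR)-1-[(tert-butyldimethylsilyl)oxy]-4a,5-dimethyl-3-(propan-2-ylidene)decahydronaphthalene-2,6-diol (C2 epimers) | O[C@@H]1CC[C@H]2[C@H](O[Si](C)(C)C(C)(C)C)C(O)C(=C(C)C)C[C@]2(C)[C@H]1C | intermediate
19 | (1S,4aR,5R,6R,8aR)-1-[(tert-butyldimethylsilyl)oxy]-6-hydroxy-4a,5-dimethyl-3-(propan-2-ylidene)octahydronaphthalen-2(1H)-one | O[C@@H]1CC[C@H]2[C@H](O[Si](C)(C)C(C)(C)C)C(=O)C(=C(C)C)C[C@]2(C)[C@H]1C | intermediate
20 | (E)-oct-2-enal | CCCCC/C=C/C=O | starting material
21 | (E)-non-3-en-1-yne | CCCCC/C=C/C#C | intermediate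
22 | dimethyl[(1E,3E)-2-methylnona-1,3-dien-1-yl]alane | CCCCC/C=C/C(C)=C/[Al](C)C | intermediate
23 | (1E,3E)-1-iodo-2-methylnona-1,3-diene | CCCCC/C=C/C(C)=C/I | intermediate
24 | ethyl acrylate | C=CC(=O)OCC | starting material
25 | ethyl (2E,4E,6E)-5-methyldodeca-2,4,6-trienoate | CCCCC/C=C/C(C)=C/C=C/C(=O)OCC | intermediate
26 | (2E,4E,6E)-5-methyldodeca-2,4,6-trienoic acid | CCCCC/C=C/C(C)=C/C=C/C(=O)O | intermediate
27 | 9-O-(tert-butyldimethylsilyl) ether of the target | CCCCC/C=C/C(C)=C/C=C/C(=O)O[C@@H]1CC[C@H]2[C@H](O[Si](C)(C)C(C)(C)C)C(=O)C(=C(C)C)C[C@]2(C)[C@H]1C | intermediate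
28 | (3R,4R,5R,9S,10R)-9-hydroxy-8-oxoeremophil-7(11)-en-3-yl (2E,4E,6E)-5-methyldodeca-2,4,6-trienoate | CCCCC/C=C/C(C)=C/C=C/C(=O)O[C@@H]1CC[C@H]2[C@H](O)C(=O)C(=C(C)C)C[C@]2(C)[C@H]1C | target

**Step count**

Total: 15 steps. Longest linear sequence: 11 steps (steps 1–9, 14, 15); the acid branch (steps 10–13) joins at step 14.

**Steps most likely to fail**

1. Step 3 (Proposed new method). The conjugate addition may take place through C9 or C7 of the enolate instead of C1, or the ylide may be quenched by proton transfer faster than it closes the ring, so that ring A does not form. The fallback uses known chemistry, gives up the annulation, sets out from 2 and comes back at 8 (it also bypasses step 2). Michael addition of commercial 2-methylcyclohexane-1,3-dione to 2 should give 2-methyl-2-(3-oxobutyl)cyclohexane-1,3-dione F1. (S)-Proline-catalysed cyclisation should give (S)-8a-methyl-3,4,8,8a-tetrahydronaphthalene-1,6(2H,7H)-dione F2 (the Wieland–Miescher ketone). Selective dithioketalisation of the conjugated carbonyl (ethane-1,2-dithiol, TsOH, AcOH; the saturated ketone is neopentylic) should give the enone dithiolane F3. Addition of MeLi (CeCl3) to the remaining ketone should give the tertiary alcohol F4. Acid-catalysed dehydration (TsOH, toluene) to the endocyclic trisubstituted olefin should give the diene dithiolane F5, and MeI/CaCO3 in aqueous MeCN should release the enone, which is 8.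

2. Step 2. The enamine may discriminate poorly between the two enantiotopic acetyl groups of an acyclic diketone, so that 4 is formed with insufficient enantiomeric purity. The fallback replaces asymmetric catalysis by resolution, sets out from 3 and comes back at 4. Cyclisation of 3 with pyrrolidine/AcOH should give racemic 4-acetyl-3,4-dimethylcyclohex-2-en-1-one F6, and the enantiomers are separated by preparative chromatography on a chiral stationary phase, the (S)-enantiomer being 4.

3. Step 8. The borane may also hydroborate the tetrasubstituted C7=C11 olefin once the C8 carbonyl has been reduced, or the silyl group may migrate from O9 to O8 during the oxidative work-up, so that the C3 alcohol is not obtained cleanly. The fallback replaces hydroboration by epoxidation and radical epoxide opening, sets out from 16 and comes back at 19 without touching the carbonyl. mCPBA should epoxidise only the electron-rich C3=C4 olefin, from the α face, to give the 3α,4α-epoxide F7. Titanocene monochloride Cp2TiCl (trivalent titanium, from Cp2TiCl2 and Zn) with 1,4-cyclohexadiene in THF should open it homolytically to the tertiary C4 radical, and hydrogen-atom transfer to the α face should give 19, with the C4 epimer removed by chromatography if it forms.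

**Further compounds**

F1 | step 3 | 2-methyl-2-(3-oxobutyl)cyclohexane-1,3-dione | CC(=O)CCC1(C)C(=O)CCCC1=O
F2 | step 3 | (S)-8a-methyl-3,4,8,8a-tetrahydronaphthalene-1,6(2H,7H)-dione | O=C1CCCC2=CC(=O)CC[C@]12C
F3 | step 3 | 6,6-(ethane-1,2-diyldisulfanediyl) dithioketal of F2 (spiro-1,3-dithiolane at the former enone carbonyl) | O=C1CCCC2=CC3(SCCS3)CC[C@]12C
F4 | step 3 | tertiary alcohol from methyl addition to the ketone of F3 (carbinol epimers) | CC1(O)CCCC2=CC3(SCCS3)CC[C@]12C
F5 | step 3 | 1,3-dithiolane of 8 | CC1=CCCC2=CC3(SCCS3)CC[C@]12C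
F6 | step 2 | racemic 4-acetyl-3,4-dimethylcyclohex-2-en-1-one | CC(=O)C1(C)CCC(=O)C=C1C
F7 | step 8 | 3α,4α-epoxide of 16 | O1[C@@H]2CC[C@H]3[C@H](O[Si](C)(C)C(C)(C)C)C(=O)C(=C(C)C)C[C@]3(C)[C@]12C
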